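## Retrosynthetic overview

1. Target 10 ⇐ dione 9: only the C2 carbinol is added at the end, by face-selective 1,2-reduction of the enone carbonyl.
2. Dione 9 ⇐ ketal 5 + (E)-isoeugenol 6: both bonds of the ethano bridge (C5–C6 and C1–C7) are cut at once. Forward, this is an enantioselective cationic [5+2] cycloaddition that closes the cyclopentane and the cycloheptene ring of the bicyclo[3.2.1]octene in one operation and sets four stereocentres.
3. Ketal 5 ⇐ phenol 4 ⇐ ether 3 ⇐ 1 + 2: oxidative dearomatisation, aromatic Claisen rearrangement, O-allylation.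
4. Ring order: both benzene rings are bought; the six-membered carbocycle of the core is the dearomatised ring of 4; the five- and seven-membered rings are formed last and together (step 4).

## Conventions and assumptions

- Core locants used in all names (dione numbering, kept for 10): C1 = MeO-bearing bridgehead, C2 = C=O (later CHOH), C3 = C–OMe, C4 = vinyl CH, C5 = allyl-bearing bridgehead, C6 = CH–CH3, C7 = CH–aryl, C8 = bridging C=O.
- Assumption: 2,3,4-trimethoxyphenol and (E)-isoeugenol are bought as catalogue compounds.
- Assumption: the sense of induction of the chiral acid in step 4 cannot be predicted with confidence; the catalyst enantiomer is chosen, on the result of the first run, to deliver 9.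

## Route

Step 1
Reactants: 1 2,3,4-trimethoxyphenol; 2 allyl bromide
Product: 3 1,2,3-trimethoxy-4-(prop-2-en-1-yloxy)benzene
Conditions: K2CO3, acetone, reflux
Reagents that add atoms: none
Why: Williamson ether synthesis, SN2 O-allylation of the phenoxide; no stereocentre.

Step 2
Reactants: 3 1,2,3-trimethoxy-4-(prop-2-en-1-yloxy)benzene
Product: 4 2,3,4-trimethoxy-6-(prop-2-en-1-yl)phenol
Conditions: PhNEt2, 200 °C, sealed tube
Reagents that add atoms: none
Why: aromatic Claisen rearrangement ([3,3]-sigmatropic shift) to the only unsubstituted ortho position, followed by tautomerisation; no stereocentre.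

Step 3
Reactants: 4 2,3,4-trimethoxy-6-(prop-2-en-1-yl)phenol
Product: 5 4,4,5,6-tetramethoxy-2-(prop-2-en-1-yl)cyclohexa-2,5-dien-1-one
Conditions: PhI(OAc)2, MeOH, 0 °C
Reagents that add atoms: methanol, CO
Why: hypervalent-iodine oxidative dearomatisation of a p-methoxyphenol, in which methanol adds para to the oxidised phenol to give the p-quinone monoketal; no stereocentre.

Step 4
Reactants: 5 4,4,5,6-tetramethoxy-2-(prop-2-en-1-yl)cyclohexa-2,5-dien-1-one; 6 (E)-isoeugenol
Product: 9 (1S,5R,6R,7S)-7-(4-hydroxy-3-methoxyphenyl)-1,3-dimethoxy-6-methyl-5-(prop-2-en-1-yl)bicyclo[3.2.1]oct-3-ene-2,8-dione, via phenoxonium cation 7 (not isolated), via C2 dimethyl ketal 8 (not isolated)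
Conditions: TRIP N-triflylphosphoramide (10 mol %, enantiomer giving the (1S,5R,6R,7S)-dione), CH2Cl2, −60 → −20 °C; then 1 M HCl, THF, 0 °C
Reagents that add atoms: water, O
Why: Proposed new method: the chiral acid ionises ketal 5 to the planar phenoxonium (oxidopentadienyl-type) cation 7, held as a contact ion pair with the chiral phosphoramide anion that also hydrogen-bonds the phenol of 6; the CH(CH3) carbon of the (E)-alkene adds to the allyl-bearing terminus C5 on the unshielded face (sets C5 and C6), the resulting p-quinone-methide/benzylic cation is closed by the enol-ether carbon C1 with the aryl group endo under the ring (sets C1 and C7, E-alkene gives trans CH3/aryl), and methanol returns to C2 to give ketal 8, which the work-up hydrolyses; the closest known reaction type is the acid-promoted cationic [5+2] cycloaddition of p-quinone monoketals with (E)-propenylbenzenes (Büchi-type), here made enantioselective by chiral-counteranion catalysis as used for quinone-ketal and oxocarbenium ion pairs.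

Step 5
Reactants: 9 (1S,5R,6R,7S)-7-(4-hydroxy-3-methoxyphenyl)-1,3-dimethoxy-6-methyl-5-(prop-2-en-1-yl)bicyclo[3.2.1]oct-3-ene-2,8-dione
Product: 10 (1R,2S,5R,6R,7S)-2-hydroxy-7-(4-hydroxy-3-methoxyphenyl)-1,3-dimethoxy-6-methyl-5-(prop-2-en-1-yl)bicyclo[3.2.1]oct-3-en-8-one
Conditions: NaBH4, CeCl3·7H2O, MeOH–THF, −78 °C
Reagents that add atoms: none
Why: Luche 1,2-reduction picks the conjugated C2 ketone over the C8 ketone, which sits between two fully substituted bridgeheads; hydride enters from the face of the one-carbon bridge because the other face is covered by the endo-aryl group on C7, which puts the new OH on the aryl side (2S).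

## Compound list

1 | 2,3,4-trimethoxyphenol | COc1ccc(O)c(OC)c1OC | starting material
2 | allyl bromide (3-bromoprop-1-ene) | C=CCBr | starting material
3 | 1,2,3-trimethoxy-4-(prop-2-en-1-yloxy)benzene | C=CCOc1ccc(OC)c(OC)c1OC | intermediate
4 | 2,3,4-trimethoxy-6-(prop-2-en-1-yl)phenol | C=CCc1cc(OC)c(OC)c(OC)c1O | intermediate
5 | 4,4,5,6-tetramethoxy-2-(prop-2-en-1-yl)cyclohexa-2,5-dien-1-one (p-quinone monoketal) | C=CCC1=CC(OC)(OC)C(OC)=C(OC)C1=O | intermediate
6 | (E)-isoeugenol (2-methoxy-4-[(1E)-prop-1-en-1-yl]phenol) | C/C=C/c1ccc(O)c(OC)c1 | starting material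
7 | phenoxonium cation (6-allyl-2,3,4-trimethoxyphenoxonium, ion pair with the chiral anion, not isolated) | C=CCC1=CC(=[O+]C)C(OC)=C(OC)C1=O | intermediate
8 | C2 dimethyl ketal of 9, (1S,5R,6R,7S)-7-(4-hydroxy-3-methoxyphenyl)-1,2,2,3-tetramethoxy-6-methyl-5-(prop-2-en-1-yl)bicyclo[3.2.1]oct-3-en-8-one (not isolated) | C=CC[C@@]12C=C(OC)C(OC)(OC)[C@@](OC)(C1=O)[C@H](c1ccc(O)c(OC)c1)[C@H]2C | intermediate
9 | (1S,5R,6R,7S)-7-(4-hydroxy-3-methoxyphenyl)-1,3-dimethoxy-6-methyl-5-(prop-2-en-1-yl)bicyclo[3.2.1]oct-3-ene-2,8-dione (7-endo-aryl, 6-exo-methyl) | C=CC[C@@]12C=C(OC)C(=O)[C@@](OC)(C1=O)[C@H](c1ccc(O)c(OC)c1)[C@H]2C | intermediate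
10 | (1R,2S,5R,6R,7S)-2-hydroxy-7-(4-hydroxy-3-methoxyphenyl)-1,3-dimethoxy-6-methyl-5-(prop-2-en-1-yl)bicyclo[3.2.1]oct-3-en-8-one (CNP0330966.1) | C=CC[C@@]12C=C(OC)[C@H](O)[C@@](OC)(C1=O)[C@H](c1ccc(O)c(OC)c1)[C@H]2C | target

## Step count and risks

Total step count: 5. Longest linear sequence: 5 steps (1 → 3 → 4 → 5 → 9 → 10); 6 enters at step 4.

The three steps most likely to fail:

**Step 4 (enantioselective [5+2]).** Enantioselectivity has no direct precedent. The known side channels of this cation chemistry can also interfere: attack at the MeO-bearing terminus, O-closure to a hydrobenzofuran isomer, and the exo-aryl series. The fallback sets out from 5 and 6. The cycloaddition is run with an achiral acid (CF3CO2H, MeCN, −30 °C, same aqueous work-up; warming lets any O-cyclised isomer re-ionise and close at carbon). This gives 9 together with its mirror image ent-9 F1 as the racemate. The racemate is separated by preparative chromatography on a chiral stationary phase, and the route is rejoined at 9.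

**Step 5 (reduction).** The C8 ketone may be reduced competitively. The fallback sets out from 9. Both carbonyls are reduced (excess NaBH4, MeOH, 0 °C) to the 2,8-diol F2. The phenol and the more accessible C2 hydroxyl are silylated (Et3SiOTf, 2,6-lutidine, −78 °C) to the bis(triethylsilyl) ether F3, while the C8 hydroxyl between two fully substituted bridgeheads stays free. Dess–Martin oxidation gives the 8-ketone F4, and HF·pyridine removes both silyl groups, which comes back to the route at 10. The C8 configuration written for F2 and F3 is the expected one and is erased again in F4.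

**Step 3 (oxidative ketalisation).** Over-oxidation to the quinone or an unstable ketal would stop the route. The fallback sets out from 4. Wessely-type acetoxylative dearomatisation (Pb(OAc)4, AcOH–CH2Cl2, 0 °C) gives the ortho-quinol acetate F5, used crude and racemic; regioisomeric quinol acetates are equally usable because all ionise to the same cation. Under the conditions of step 4, F5 loses acetate to give cation 7 and reacts with 6, so ketal 5 is bypassed and the route is rejoined at 9.

## Further compounds

F1 | step 4 | ent-9, (1R,5S,6S,7R)-7-(4-hydroxy-3-methoxyphenyl)-1,3-dimethoxy-6-methyl-5-(prop-2-en-1-yl)bicyclo[3.2.1]oct-3-ene-2,8-dione | C=CC[C@]12C=C(OC)C(=O)[C@](OC)(C1=O)[C@@H](c1ccc(O)c(OC)c1)[C@@H]2C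
F2 | step 5 | 2,8-diol of 9 (2S as in 10; 8-OH on the side of the C6–C7 bridge, 8R) | C=CC[C@@]12C=C(OC)[C@H](O)[C@@](OC)([C@@H]1O)[C@H](c1ccc(O)c(OC)c1)[C@H]2C
F3 | step 5 | bis(triethylsilyl) ether of F2 (silyl on the phenol oxygen and on the C2 oxygen; 8-OH free) | C=CC[C@@]12C=C(OC)[C@H](O[Si](CC)(CC)CC)[C@@](OC)([C@@H]1O)[C@H](c1ccc(O[Si](CC)(CC)CC)c(OC)c1)[C@H]2C
F4 | step 5 | bis(triethylsilyl) ether of 10 (8-ketone restored) | C=CC[C@@]12C=C(OC)[C@H](O[Si](CC)(CC)CC)[C@@](OC)(C1=O)[C@H](c1ccc(O[Si](CC)(CC)CC)c(OC)c1)[C@H]2C
F5 | step 3 | 6-acetoxy-4,5,6-trimethoxy-2-(prop-2-en-1-yl)cyclohexa-2,4-dien-1-one (racemic; its stereocentre is lost on ionisation) | C=CCC1=CC(OC)=C(OC)C(OC)(OC(C)=O)C1=O
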